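**Retrosynthetic overview**

1. Numbering (hydroazulene): C1 (CMe2), C2 (CHOH), C3, C3a (ring-fusion CH), C4 (C=O), C5 (quaternary C), C6 (CHMe), C7, C8, C8a (ring-fusion C–OH). Last disconnections: silyl ethers, the butenolide (Bestmann ylide on an α-hydroxy ketone) and the C5 side chain (Michael addition anti to the C6 methyl).
2. Key disconnection: C3a–C4 and C5–C6 together. Methylketene (C4 + C5) is a two-carbon linchpin between a cyclopentenyl anion at C3a and an allylic chloride at C6, a formal [5+2] annulation that closes the seven-membered ring.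
3. Enabling feature: the C4 ketone is flanked by C3a, a cyclopentane carbon next to C3 that can be the carbanionic end of a C3=C3a alkene, and by its α-carbon C5. C6 is tied to C8a by the C7–C8 bridge, which as a cis alkene makes C6 an allylic electrophile held over the enolate; a seven-membered enolendo closure is allowed.
4. The five-carbon partner comes from 2,2-dimethylcyclopentane-1,3-dione (C1–C3a, C8a; CBS desymmetrization sets C2) and (R)-but-3-yn-2-ol (C6, C7, C8 and the C6 methyl; sets C6). C8a is set by 1,2-addition anti to the C2 silyloxy group.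
5. Ring order: cyclopentane (bought as the dione), cycloheptane (key step), butenolide (last). The C3=C3a and C7=C8 alkenes are removed in one hydrogenation, which sets C3a.

Key step: step 11

Assumption: (R)-but-3-yn-2-ol, 2-bromopropanoyl bromide and 2-(benzyloxy)-N-methoxy-N-methylacetamide are taken as purchasable; the route has not been run and all outcomes are expectations.

**Step 1**
Reactants: 1 2,2-dimethylcyclopentane-1,3-dione
Product: 2 (R)-3-hydroxy-2,2-dimethylcyclopentan-1-one
Conditions: (S)-Me-CBS (10 mol %), catecholborane (1.1 equiv), toluene, −60 °C; aq. NaOH work-up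
Reagents that add atoms: none
Why: Corey–Bakshi–Shibata reduction desymmetrizes the prochiral dione; with the quaternary carbon as the large group the (S)-catalyst should give the (R)-carbinol (later C2), and the hydroxy ketone is reduced more slowly than the dione.

**Step 2**
Reactants: 2 (R)-3-hydroxy-2,2-dimethylcyclopentan-1-one
Product: 3 (R)-3-[(tert-butyldimethylsilyl)oxy]-2,2-dimethylcyclopentan-1-one
Conditions: TBSCl, imidazole, DMF, 23 °C
Reagents that add atoms: tert-butyldimethylsilyl chloride, CC(C)(C)[Si](C)(C)Cl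
Why: Standard silylation of a secondary alcohol; the bulky ether later steers additions to the opposite ring face.

**Step 3**
Reactants: 3 (R)-3-[(tert-butyldimethylsilyl)oxy]-2,2-dimethylcyclopentan-1-one
Product: 5 (R)-4-[(tert-butyldimethylsilyl)oxy]-5,5-dimethylcyclopent-2-en-1-one, via trimethylsilyl enol ether 4 (not isolated)
Conditions: LiHMDS, TMSCl, THF, −78 °C; then Pd(OAc)2 (1.05 equiv), MeCN, 23 °C
Reagents that add atoms: none
Why: Saegusa–Ito oxidation; only one α-position is enolizable, so a single silyl enol ether forms and Pd(II) dehydrosilylation should give the enone.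

**Step 4**
Reactants: 5 (R)-4-[(tert-butyldimethylsilyl)oxy]-5,5-dimethylcyclopent-2-en-1-one
Product: 7 (R)-2-bromo-4-[(tert-butyldimethylsilyl)oxy]-5,5-dimethylcyclopent-2-en-1-one, via dibromide 6 (not isolated)
Conditions: Br2, CH2Cl2, 0 °C; then Et3N, 0 → 23 °C
Reagents that add atoms: bromine, BrBr
Why: α-Bromination of an enone by bromine addition and E1cB loss of HBr, a routine way to place a halogen on the enone α-carbon (later C3a).

**Step 5**
Reactants: 8 (R)-but-3-yn-2-ol
Product: 9 (R)-4-iodobut-3-yn-2-ol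
Conditions: NIS, AgNO3 (10 mol %), acetone, 23 °C
Reagents that add atoms: N-iodosuccinimide, O=C1CCC(=O)N1I
Why: Silver-catalysed electrophilic iodination of a terminal alkyne; the carbinol stereocentre is not touched.

**Step 6**
Reactants: 9 (R)-4-iodobut-3-yn-2-ol
Product: 10 (R,Z)-4-iodobut-3-en-2-ol
Conditions: 2-nitrobenzenesulfonohydrazide, Et3N, THF–i-PrOH, 23 °C
Reagents that add atoms: none
Why: Diimide reduction transfers two hydrogens syn in a concerted step, so the iodoalkyne should give the (Z)-iodoalkene.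

**Step 7**
Reactants: 7 (R)-2-bromo-4-[(tert-butyldimethylsilyl)oxy]-5,5-dimethylcyclopent-2-en-1-one; 10 (R,Z)-4-iodobut-3-en-2-ol
Product: 13 {[(1R,4R)-2-bromo-4-[(tert-butyldimethylsilyl)oxy]-5,5-dimethyl-1-[(1Z,3R)-3-[(trimethylsilyl)oxy]but-1-en-1-yl]cyclopent-2-en-1-yl]oxy}trimethylsilane, via dilithio reagent 11 (not isolated), via dilithium dialkoxide 12 (not isolated)
Conditions: 10 (1.3 equiv), t-BuLi (3.9 equiv), Et2O, −78 °C; then 7, THF, −78 °C; then TMSCl, Et3N, −78 → 23 °C
Reagents that add atoms: chlorotrimethylsilane, C[Si](C)(C)Cl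
Why: Iodine–lithium exchange keeps the Z geometry and the alkenyllithium adds 1,2 to the non-enolizable ketone from the face opposite the silyloxy group, which should set the tertiary carbinol (later C8a) with its oxygen cis to OTBS; both alkoxides are trapped as TMS ethers.

**Step 8**
Reactants: 13 bis-TMS ether
Product: 14 (2R,3Z)-4-[(1R,4R)-2-bromo-4-[(tert-butyldimethylsilyl)oxy]-5,5-dimethyl-1-[(trimethylsilyl)oxy]cyclopent-2-en-1-yl]but-3-en-2-ol
Conditions: K2CO3 (cat.), MeOH, 0 °C, short contact
Reagents that add atoms: none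
Why: Selective methanolysis; the secondary allylic TMS ether should cleave much faster than the hindered tertiary one.

**Step 9**
Reactants: 14 allylic alcohol
Product: 15 {[(1R,4R)-2-bromo-4-[(tert-butyldimethylsilyl)oxy]-1-[(1Z,3S)-3-chlorobut-1-en-1-yl]-5,5-dimethylcyclopent-2-en-1-yl]oxy}trimethylsilane
Conditions: hexachloroacetone, PPh3, CH2Cl2, 0 °C; used at once
Reagents that add atoms: hexachloroacetone, O=C(C(Cl)(Cl)Cl)C(Cl)(Cl)Cl
Why: Appel-type chlorination of an allylic alcohol with hexachloroacetone/triphenylphosphine goes by SN2 on the alkoxyphosphonium ion, so it should give the (S)-chloride with inversion and without allylic transposition.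

**Step 10**
Reactants: 16 2-bromopropanoyl bromide
Product: 17 methylketene (prop-1-en-1-one), as a cold THF solution
Conditions: activated Zn, THF, −10 °C, reduced pressure; co-distilled into a −78 °C receiver; used at once
Reagents that add atoms: none
Why: Zinc dehalogenation of an α-bromoacyl bromide is the standard route to salt-free aldoketene solutions.

**Step 11**
Reactants: 15 (S)-allylic chloride; 17 methylketene
Product: 20 (2R,6R,8aR)-2-[(tert-butyldimethylsilyl)oxy]-1,1,5,6-tetramethyl-8a-[(trimethylsilyl)oxy]-2,5,6,8a-tetrahydroazulen-4(1H)-one (mixture at C5), via alkenyllithium 18 (not isolated), via lithium dienolate 19 (not isolated)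
Conditions: t-BuLi (2.05 equiv), THF–Et2O–pentane 4:1:1, −100 °C, 10 min; 17 (1.05 equiv), −100 → −78 °C; then warm to 23 °C, 12 h
Reagents that add atoms: none
Why: Bromine–lithium exchange at −100 °C (as in Parham cyclialkylations, where a tethered alkyl chloride survives) gives alkenyllithium 18, which adds to the carbonyl carbon of methylketene to give lithium dienolate 19 and so the C3a–C4 bond; on warming, the enolate carbon displaces the allylic chloride to form the C5–C6 bond and the cycloheptadienone. The closest known reaction types are the addition of organolithiums to ketenes to give ketone enolates and the intramolecular C-alkylation of lithium enolates by allylic halides. The seven-membered ring closes in the 7-(enolendo)-exo-tet mode, which Baldwin's enolate rules allow, whereas SN2′ attack on the nearer alkene carbon would be 5-(enolendo) and is disfavoured. C6 is set by SN2 inversion of the (S)-chloride derived from (R)-but-3-yn-2-ol, which places the methyl cis to the C8a oxygen; C5 forms as a mixture that does not matter because it is re-enolized in step 13. The step needs C- over O-alkylation and exchange without attack on the chloride: the lithium enolate in THF without polar additive, the soft allylic chloride and the cis C7=C8 alkene that holds C6 over the enolate carbon should secure the first, and exchange at −100 °C followed at once by the ketene the second.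

**Step 12**
Reactants: 21 2-(benzyloxy)-N-methoxy-N-methylacetamide
Product: 22 1-(benzyloxy)but-3-en-2-one
Conditions: vinylmagnesium bromide, THF, 0 °C; inverse quench into cold aq. HCl
Reagents that add atoms: vinylmagnesium bromide, C=C[Mg]Br
Why: Weinreb ketone synthesis; the chelated tetrahedral intermediate prevents over-addition and the acidic quench keeps the released amine from adding to the vinyl ketone.

**Step 13**
Reactants: 20 bicyclic dienone; 22 1-(benzyloxy)but-3-en-2-one
Product: 24 (2R,5S,6R,8aR)-5-[4-(benzyloxy)-3-oxobutyl]-2-[(tert-butyldimethylsilyl)oxy]-1,1,5,6-tetramethyl-8a-[(trimethylsilyl)oxy]-2,5,6,8a-tetrahydroazulen-4(1H)-one, via lithium enolate 23 (not isolated)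
Conditions: LDA (1.05 equiv), THF, −78 °C; then 22, −78 °C, 1 h; AcOH quench at −78 °C
Reagents that add atoms: none
Why: Kinetic deprotonation can occur only at C5 because C3a is sp2; Michael addition of enolate 23 to the vinyl ketone should occur anti to the C6 methyl, which A(1,3) strain holds pseudoaxial, setting the quaternary C5 with its methyl cis to the C6 methyl.

**Step 14**
Reactants: 24 Michael adduct
Product: 25 (2R,3aS,5S,6R,8aS)-2-[(tert-butyldimethylsilyl)oxy]-5-(4-hydroxy-3-oxobutyl)-1,1,5,6-tetramethyl-8a-[(trimethylsilyl)oxy]octahydroazulen-4(1H)-one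
Conditions: H2 (1–3 atm), 10 % Pd/C, EtOAc, 23 °C
Reagents that add atoms: none
Why: Heterogeneous hydrogenation saturates both ring alkenes and hydrogenolyses the benzyl ether; hydrogen should add to C3=C3a from the face opposite the two allylic silyloxy groups (C2, C8a), setting C3a–H trans to the C8a oxygen (trans ring fusion).

**Step 15**
Reactants: 25 α-hydroxy ketone
Product: 27 (2R,3aS,5S,6R,8aS)-2-[(tert-butyldimethylsilyl)oxy]-1,1,5,6-tetramethyl-5-[2-(5-oxo-2,5-dihydrofuran-3-yl)ethyl]-8a-[(trimethylsilyl)oxy]octahydroazulen-4(1H)-one, via ester ylide 26 (not isolated)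
Conditions: Ph3P=C=C=O (1.3 equiv), toluene, 90 °C
Reagents that add atoms: (triphenylphosphoranylidene)ketene, O=C=C=P(c1ccccc1)(c1ccccc1)c1ccccc1
Why: Bestmann's ylide acylates the primary alcohol to ester ylide 26, which closes by intramolecular Wittig reaction on the adjacent ketone to the β-substituted butenolide (the cardenolide method); the hindered C4 ketone and the silyl ethers should not react.

**Step 16**
Reactants: 27 bis-silyl ether
Product: 28 (2R,3aS,5S,6R,8aS)-2,8a-dihydroxy-1,1,5,6-tetramethyl-5-[2-(5-oxo-2,5-dihydrofuran-3-yl)ethyl]octahydroazulen-4(1H)-one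
Conditions: HF·pyridine, THF, 0 → 23 °C
Reagents that add atoms: none
Why: Acidic fluoride cleavage of both silyl ethers; the β-hydroxy ketone (base-sensitive) and the butenolide should tolerate these conditions.

**Compound list**

1 | 2,2-dimethylcyclopentane-1,3-dione | CC1(C)C(=O)CCC1=O | starting material
2 | (R)-3-hydroxy-2,2-dimethylcyclopentan-1-one | O=C1CC[C@@H](O)C1(C)C | intermediate
3 | (R)-3-[(tert-butyldimethylsilyl)oxy]-2,2-dimethylcyclopentan-1-one | O=C1CC[C@@H](O[Si](C)(C)C(C)(C)C)C1(C)C | intermediate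
4 | trimethylsilyl enol ether of 3 (silyloxy carbon unchanged) | C[Si](C)(C)OC1=CC[C@@H](O[Si](C)(C)C(C)(C)C)C1(C)C | intermediate (not isolated)
5 | (R)-4-[(tert-butyldimethylsilyl)oxy]-5,5-dimethylcyclopent-2-en-1-one | O=C1C=C[C@@H](O[Si](C)(C)C(C)(C)C)C1(C)C | intermediate
6 | 2,3-dibromo adduct of 5 (mixture at the two C–Br carbons, silyloxy carbon unchanged) | O=C1C(Br)C(Br)[C@@H](O[Si](C)(C)C(C)(C)C)C1(C)C | intermediate (not isolated)
7 | (R)-2-bromo-4-[(tert-butyldimethylsilyl)oxy]-5,5-dimethylcyclopent-2-en-1-one | O=C1C(Br)=C[C@@H](O[Si](C)(C)C(C)(C)C)C1(C)C | intermediate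
8 | (R)-but-3-yn-2-ol | C[C@@H](O)C#C | starting material
9 | (R)-4-iodobut-3-yn-2-ol | C[C@@H](O)C#CI | intermediate
10 | (R,Z)-4-iodobut-3-en-2-ol | C[C@@H](O)/C=C\I | intermediate
11 | lithium (R,Z)-4-lithiobut-3-en-2-olate | C[C@@H](O[Li])/C=C\[Li] | intermediate (not isolated)
12 | dilithium dialkoxide of the 1,2-adduct of 11 to 7 (new C–O cis to OTBS) | C[C@@H](O[Li])/C=C\[C@]1(O[Li])C(Br)=C[C@@H](O[Si](C)(C)C(C)(C)C)C1(C)C | intermediate (not isolated)
13 | {[(1R,4R)-2-bromo-4-[(tert-butyldimethylsilyl)oxy]-5,5-dimethyl-1-[(1Z,3R)-3-[(trimethylsilyl)oxy]but-1-en-1-yl]cyclopent-2-en-1-yl]oxy}trimethylsilane | C[C@@H](O[Si](C)(C)C)/C=C\[C@]1(O[Si](C)(C)C)C(Br)=C[C@@H](O[Si](C)(C)C(C)(C)C)C1(C)C | intermediate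
14 | (2R,3Z)-4-[(1R,4R)-2-bromo-4-[(tert-butyldimethylsilyl)oxy]-5,5-dimethyl-1-[(trimethylsilyl)oxy]cyclopent-2-en-1-yl]but-3-en-2-ol | C[C@@H](O)/C=C\[C@]1(O[Si](C)(C)C)C(Br)=C[C@@H](O[Si](C)(C)C(C)(C)C)C1(C)C | intermediate
15 | {[(1R,4R)-2-bromo-4-[(tert-butyldimethylsilyl)oxy]-1-[(1Z,3S)-3-chlorobut-1-en-1-yl]-5,5-dimethylcyclopent-2-en-1-yl]oxy}trimethylsilane | C[C@H](Cl)/C=C\[C@]1(O[Si](C)(C)C)C(Br)=C[C@@H](O[Si](C)(C)C(C)(C)C)C1(C)C | intermediate
16 | 2-bromopropanoyl bromide | CC(Br)C(=O)Br | starting material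
17 | methylketene (prop-1-en-1-one) | CC=C=O | intermediate
18 | alkenyllithium from 15 (Br replaced by Li) | C[C@H](Cl)/C=C\[C@]1(O[Si](C)(C)C)C([Li])=C[C@@H](O[Si](C)(C)C(C)(C)C)C1(C)C | intermediate (not isolated)
19 | lithium (Z)-dienolate: 1-propen-1-olate on the cyclopentene carbon that carried Li, methyl cis to OLi | C[C@H](Cl)/C=C\[C@]1(O[Si](C)(C)C)C(/C(O[Li])=C/C)=C[C@@H](O[Si](C)(C)C(C)(C)C)C1(C)C | intermediate (not isolated)
20 | (2R,6R,8aR)-2-[(tert-butyldimethylsilyl)oxy]-1,1,5,6-tetramethyl-8a-[(trimethylsilyl)oxy]-2,5,6,8a-tetrahydroazulen-4(1H)-one (C3=C3a and C7=C8 alkenes, C6 methyl cis to the C8a oxygen, mixture at C5) | C[C@@H]1C=C[C@]2(O[Si](C)(C)C)C(=C[C@@H](O[Si](C)(C)C(C)(C)C)C2(C)C)C(=O)C1C | intermediate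
21 | 2-(benzyloxy)-N-methoxy-N-methylacetamide | CON(C)C(=O)COCc1ccccc1 | starting material
22 | 1-(benzyloxy)but-3-en-2-one | C=CC(=O)COCc1ccccc1 | intermediate
23 | lithium enolate of 20 (C4–OLi, C4=C5) | C[C@@H]1C=C[C@]2(O[Si](C)(C)C)C(=C[C@@H](O[Si](C)(C)C(C)(C)C)C2(C)C)C(O[Li])=C1C | intermediate (not isolated)
24 | (2R,5S,6R,8aR)-5-[4-(benzyloxy)-3-oxobutyl]-2-[(tert-butyldimethylsilyl)oxy]-1,1,5,6-tetramethyl-8a-[(trimethylsilyl)oxy]-2,5,6,8a-tetrahydroazulen-4(1H)-one | C[C@@H]1C=C[C@]2(O[Si](C)(C)C)C(=C[C@@H](O[Si](C)(C)C(C)(C)C)C2(C)C)C(=O)[C@@]1(C)CCC(=O)COCc1ccccc1 | intermediate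
25 | (2R,3aS,5S,6R,8aS)-2-[(tert-butyldimethylsilyl)oxy]-5-(4-hydroxy-3-oxobutyl)-1,1,5,6-tetramethyl-8a-[(trimethylsilyl)oxy]octahydroazulen-4(1H)-one | C[C@@H]1CC[C@]2(O[Si](C)(C)C)[C@H](C[C@@H](O[Si](C)(C)C(C)(C)C)C2(C)C)C(=O)[C@@]1(C)CCC(=O)CO | intermediate
26 | (triphenylphosphoranylidene)acetate ester of the primary alcohol of 25 | C[C@@H]1CC[C@]2(O[Si](C)(C)C)[C@H](C[C@@H](O[Si](C)(C)C(C)(C)C)C2(C)C)C(=O)[C@@]1(C)CCC(=O)COC(=O)C=P(c1ccccc1)(c1ccccc1)c1ccccc1 | intermediate (not isolated)
27 | (2R,3aS,5S,6R,8aS)-2-[(tert-butyldimethylsilyl)oxy]-1,1,5,6-tetramethyl-5-[2-(5-oxo-2,5-dihydrofuran-3-yl)ethyl]-8a-[(trimethylsilyl)oxy]octahydroazulen-4(1H)-one | C[C@@H]1CC[C@]2(O[Si](C)(C)C)[C@H](C[C@@H](O[Si](C)(C)C(C)(C)C)C2(C)C)C(=O)[C@@]1(C)CCC1=CC(=O)OC1 | intermediate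
28 | (2R,3aS,5S,6R,8aS)-2,8a-dihydroxy-1,1,5,6-tetramethyl-5-[2-(5-oxo-2,5-dihydrofuran-3-yl)ethyl]octahydroazulen-4(1H)-one | C[C@@H]1CC[C@]2(O)[C@H](C[C@@H](O)C2(C)C)C(=O)[C@@]1(C)CCC1=CC(=O)OC1 | target

**Step count and risks**

Total step count: 16. Longest linear sequence: 12 (steps 1–4, 7–9, 11, 13–16).

Steps most likely to fail:

Step 11. The alkenyllithium may alkylate itself on the allylic chloride before the ketene arrives, the ketene may oligomerize on the enolate, or the dienolate may close through oxygen. The fallback makes the two bonds in separate, individually known steps and sets out from 13. Bromine–lithium exchange (t-BuLi, −78 °C; no electrophile in the chain) and addition to propanal would give the allylic alcohol F1. Dess–Martin oxidation would give the ethyl alkenyl ketone F2, and K2CO3/MeOH the secondary alcohol F3. Hexachloroacetone/PPh3 would give the (S)-chloride F4, and KHMDS in THF would then close the ring by the same 7-(enolendo)-exo-tet alkylation, coming back to the route at 20.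

Step 13. Proton transfer from the α-alkoxy ketone to the hindered enolate, 1,2-addition or anionic polymerization of the vinyl ketone may prevail over conjugate addition. The fallback replaces the Michael addition by an SN2 alkylation and builds the butenolide from a furan, setting out from 20. LDA and then 3-(2-iodoethyl)furan (THF/DMPU) would give the furylethyl ketone F5, again by attack anti to the C6 methyl. H2 on Pd/C would give the saturated ketone F6. Singlet oxygen with i-Pr2NEt (rose bengal, hν, −78 °C) would give the γ-hydroxybutenolide F7, and NaBH4 at 0 °C would reduce its lactol to the butenolide, coming back at 27.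

Step 14. Hydrogen may be delivered to the wrong face of C3=C3a (cis ring fusion), and the doubly allylic C8a–O bond may be hydrogenolysed on palladium before C7=C8 is saturated. The fallback sets C3a by enolate protonation instead of surface hydrogenation and sets out from 24. Conjugate reduction of the enone with Stryker's reagent, [(Ph3P)CuH]6, and protonation of the resulting enolate would give the C3a–H ketone F8, which can be equilibrated at C3a with DBU if needed. H2 on Pd(OH)2/C would then saturate C7=C8 and cleave the benzyl ether, coming back at 25.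

**Further compounds**

F1 | step 11 | 1-[(3R,5R)-2-bromo-free cyclopentenyl]propan-1-ol: allylic alcohol from 13 with CH(OH)CH2CH3 in place of Br (mixture at the new carbinol) | C[C@@H](O[Si](C)(C)C)/C=C\[C@]1(O[Si](C)(C)C)C(C(O)CC)=C[C@@H](O[Si](C)(C)C(C)(C)C)C1(C)C
F2 | step 11 | ethyl alkenyl ketone: 13 with C(=O)CH2CH3 in place of Br | C[C@@H](O[Si](C)(C)C)/C=C\[C@]1(O[Si](C)(C)C)C(C(=O)CC)=C[C@@H](O[Si](C)(C)C(C)(C)C)C1(C)C
F3 | step 11 | secondary (R)-allylic alcohol of F2 (tertiary TMS ether kept) | C[C@@H](O)/C=C\[C@]1(O[Si](C)(C)C)C(C(=O)CC)=C[C@@H](O[Si](C)(C)C(C)(C)C)C1(C)C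
F4 | step 11 | (S)-allylic chloride of F3 | C[C@H](Cl)/C=C\[C@]1(O[Si](C)(C)C)C(C(=O)CC)=C[C@@H](O[Si](C)(C)C(C)(C)C)C1(C)C
F5 | step 13 | 5-[2-(furan-3-yl)ethyl] analogue of 24 (dienone, C5 methyl cis to C6 methyl) | C[C@@H]1C=C[C@]2(O[Si](C)(C)C)C(=C[C@@H](O[Si](C)(C)C(C)(C)C)C2(C)C)C(=O)[C@@]1(C)CCc1ccoc1
F6 | step 13 | octahydroazulenone from F5 (trans ring fusion, furan kept) | C[C@@H]1CC[C@]2(O[Si](C)(C)C)[C@H](C[C@@H](O[Si](C)(C)C(C)(C)C)C2(C)C)C(=O)[C@@]1(C)CCc1ccoc1
F7 | step 13 | γ-hydroxybutenolide from F6 (5-hydroxy-2(5H)-furanon-4-yl, mixture at the lactol carbon) | C[C@@H]1CC[C@]2(O[Si](C)(C)C)[C@H](C[C@@H](O[Si](C)(C)C(C)(C)C)C2(C)C)C(=O)[C@@]1(C)CCC1=CC(=O)OC1O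
F8 | step 14 | 24 with C3–C3a saturated (C3a–H trans to the C8a oxygen), C7=C8 and benzyl ether kept | C[C@@H]1C=C[C@]2(O[Si](C)(C)C)[C@H](C[C@@H](O[Si](C)(C)C(C)(C)C)C2(C)C)C(=O)[C@@]1(C)CCC(=O)COCc1ccccc1
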